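Ring B, the 2H-pyran ring, holds a single cis alkene, C3=C4, lying between the aromatic carbon C4a and the oxygen-bearing quaternary carbon C2. Everything rests on making this alkene by ring-closing metathesis of a 2-vinylaryl ether of a tertiary vinyl carbinol. The carbinol is (R)-linalool, whose stereocentre becomes C2 untouched; it is joined to the arene by SNAr beside an aldehyde that then becomes the C4 vinyl group. The third alkene of the linalyl chain is masked as its epoxide during the metathesis and later becomes the E allylic tertiary alcohol. A Heck reaction with an allylic alcohol finally attaches the aryl ketone arm at C5.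

Key step: step 6

Remark on the chemistry: commercial (R)-(−)-linalool of high enantiomeric purity is assumed, because its stereocentre is carried through unchanged and no later step can enrich it.

Step 1
Reactants: 1 4-bromo-2-fluorophenol
Product: 2 4-bromo-2-fluoro-1-{[2-(trimethylsilyl)ethoxy]methoxy}benzene
Conditions: NaH, SEMCl, THF, 0 °C → rt
Reagents that add atoms: 2-(trimethylsilyl)ethoxymethyl chloride (SEMCl), C[Si](C)(C)CCOCCl
Why: Williamson-type O-alkylation of the phenoxide with the chloromethyl ether gives a small, base-stable acetal ether that later falls to fluoride.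

Step 2
Reactants: 2 4-bromo-2-fluoro-1-{[2-(trimethylsilyl)ethoxy]methoxy}benzene
Product: 4 6-bromo-2-fluoro-3-{[2-(trimethylsilyl)ethoxy]methoxy}benzaldehyde, via aryllithium 3 (not isolated)
Conditions: LiN(iPr)2, THF, −78 °C; DMF, −78 → −20 °C; H2O
Reagents that add atoms: N,N-dimethylformamide (DMF), CN(C)C=O
Why: Directed ortho-lithiation and formylation: the amide base removes the most acidic proton, the one flanked by F and Br, without bromine–lithium exchange, and the cold aryllithium is trapped by DMF before it can lose lithium halide.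

Step 3
Reactants: 4 6-bromo-2-fluoro-3-{[2-(trimethylsilyl)ethoxy]methoxy}benzaldehyde; 5 (R)-(−)-linalool
Product: 7 6-bromo-2-{[(3R)-3,7-dimethylocta-1,6-dien-3-yl]oxy}-3-{[2-(trimethylsilyl)ethoxy]methoxy}benzaldehyde, via potassium linaloolate 6 (not isolated)
Conditions: 5 (1.3 equiv), KN(SiMe3)2 (1.2 equiv), THF, 0 °C; then 4, 0 °C → rt
Reagents that add atoms: none
Why: Nucleophilic aromatic substitution (SNAr): the tertiary alkoxide, which has no α-hydrogen and so cannot reduce the aldehyde, displaces the fluoride activated by the ortho formyl group, and since no bond at the carbinol carbon is broken the R configuration of linalool is carried over unchanged.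

Step 4
Reactants: 7 6-bromo-2-{[(3R)-3,7-dimethylocta-1,6-dien-3-yl]oxy}-3-{[2-(trimethylsilyl)ethoxy]methoxy}benzaldehyde
Product: 8 1-bromo-3-{[(3R)-3,7-dimethylocta-1,6-dien-3-yl]oxy}-2-ethenyl-4-{[2-(trimethylsilyl)ethoxy]methoxy}benzene
Conditions: MePPh3Br, KOtBu, THF, 0 °C → rt
Reagents that add atoms: methyltriphenylphosphonium bromide, C[P+](c1ccccc1)(c1ccccc1)c1ccccc1.[Br-]
Why: Wittig methylenation of the non-enolisable aldehyde turns the SNAr-activating group into the vinyl group that will supply C4.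

Step 5
Reactants: 8 1-bromo-3-{[(3R)-3,7-dimethylocta-1,6-dien-3-yl]oxy}-2-ethenyl-4-{[2-(trimethylsilyl)ethoxy]methoxy}benzene
Product: 9 1-bromo-3-{[(3R)-5-(3,3-dimethyloxiran-2-yl)-3-methylpent-1-en-3-yl]oxy}-2-ethenyl-4-{[2-(trimethylsilyl)ethoxy]methoxy}benzene
Conditions: mCPBA (1.05 equiv), NaHCO3, CH2Cl2, 0 °C
Reagents that add atoms: 3-chloroperoxybenzoic acid (mCPBA), OOC(=O)c1cccc(Cl)c1
Why: Prilezhaev epoxidation: the trisubstituted alkene is much more nucleophilic than the twisted aryl vinyl group and the vinyl group on the ether carbon, so one equivalent of buffered peracid should epoxidise it alone; the new oxirane centre forms without control, as both epimers, and is erased in step 7.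

Step 6
Reactants: 9 1-bromo-3-{[(3R)-5-(3,3-dimethyloxiran-2-yl)-3-methylpent-1-en-3-yl]oxy}-2-ethenyl-4-{[2-(trimethylsilyl)ethoxy]methoxy}benzene
Product: 10 (2R)-5-bromo-2-[2-(3,3-dimethyloxiran-2-yl)ethyl]-2-methyl-8-{[2-(trimethylsilyl)ethoxy]methoxy}-2H-chromene
Conditions: second-generation Hoveyda–Grubbs catalyst RuCl2(H2IMes)(=CH-C6H4-2-OiPr) (5 mol %), toluene (0.01 M), 70 °C, N2 sparge
Reagents that add atoms: none
Why: Ring-closing olefin metathesis: the ruthenium alkylidene loads on one of the two monosubstituted alkenes of 9, adds across the other by [2+2] cycloaddition to a ruthenacyclobutane, and cycloreversion releases the C3=C4 alkene with loss of ethylene. The closest known reaction type is the metathesis closure of 2-vinylphenyl allyl ethers to 2H-chromenes. Only ring B is closed, a six-membered ring made by joining the two internal alkene carbons (C3 and C4), and the ring size forces the cis alkene. No stereocentre is created, and C2 keeps the R configuration of linalool because none of its four bonds is touched. The step needs the two vinyl groups to pair only with each other; this is secured by masking the third alkene of the linalyl chain as an epoxide (as a free alkene it would close a cyclopentene with the C2 vinyl group) and by high dilution against dimerisation. The fully substituted C2 favours the cyclising conformer (Thorpe–Ingold effect), which should offset slow loading on the 2,6-disubstituted styrene.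

Step 7
Reactants: 10 (2R)-5-bromo-2-[2-(3,3-dimethyloxiran-2-yl)ethyl]-2-methyl-8-{[2-(trimethylsilyl)ethoxy]methoxy}-2H-chromene
Product: 13 (3E)-5-[(2R)-5-bromo-2-methyl-8-{[2-(trimethylsilyl)ethoxy]methoxy}-2H-chromen-2-yl]-2-methylpent-3-en-2-ol, via hydroxy selenide 11 (not isolated), via selenoxide 12 (not isolated)
Conditions: (PhSe)2, NaBH4, EtOH, rt → 70 °C; then THF, 30% H2O2, pyridine, 0 °C → rt
Reagents that add atoms: none
Why: Epoxide opening by selenolate followed by selenoxide syn-elimination: PhSe− attacks the less hindered oxirane CH by SN2, and the selenoxide can only eliminate away from the hydrogen-free carbinol carbon, which should give the E allylic tertiary alcohol and removes the uncontrolled oxirane centre.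

Step 8
Reactants: 14 2,4-dihydroxybenzaldehyde
Product: 15 2,4-bis[(tert-butyldimethylsilyl)oxy]benzaldehyde
Conditions: TBSCl (2.3 equiv), imidazole, DMF, rt
Reagents that add atoms: tert-butyldimethylsilyl chloride (TBSCl), CC(C)(C)[Si](C)(C)Cl
Why: Imidazole-promoted silylation protects both phenols as silyl ethers that fall in the final fluoride step.

Step 9
Reactants: 15 2,4-bis[(tert-butyldimethylsilyl)oxy]benzaldehyde
Product: 16 1-{2,4-bis[(tert-butyldimethylsilyl)oxy]phenyl}prop-2-en-1-ol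
Conditions: CH2=CHMgBr, THF, −78 → 0 °C; H2O
Reagents that add atoms: vinylmagnesium bromide, C=C[Mg]Br
Why: Grignard 1,2-addition to the aldehyde at low temperature, where the magnesium alkoxide should not trigger silyl migration, gives the racemic allylic alcohol, whose carbinol centre is oxidised away in step 10.

Step 10
Reactants: 13 (3E)-5-[(2R)-5-bromo-2-methyl-8-{[2-(trimethylsilyl)ethoxy]methoxy}-2H-chromen-2-yl]-2-methylpent-3-en-2-ol; 16 1-{2,4-bis[(tert-butyldimethylsilyl)oxy]phenyl}prop-2-en-1-ol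
Product: 18 1-{2,4-bis[(tert-butyldimethylsilyl)oxy]phenyl}-3-[(2R)-2-[(2E)-4-hydroxy-4-methylpent-2-en-1-yl]-2-methyl-8-{[2-(trimethylsilyl)ethoxy]methoxy}-2H-chromen-5-yl]propan-1-one, via enol 17 (not isolated)
Conditions: Pd(OAc)2 (5 mol %), P(t-Bu)3·HBF4 (10 mol %), Cy2NMe, dioxane, 80 °C
Reagents that add atoms: none
Why: Heck reaction of an aryl bromide with an allylic alcohol: zerovalent palladium inserts into the C–Br bond, the aryl group adds to the terminal alkene carbon of 16, and β-hydride elimination toward the carbinol C–H gives an enol that tautomerises to the saturated aryl ketone, while the internal, hindered chromene and E alkenes of 13 should not compete.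

Step 11
Reactants: 18 1-{2,4-bis[(tert-butyldimethylsilyl)oxy]phenyl}-3-[(2R)-2-[(2E)-4-hydroxy-4-methylpent-2-en-1-yl]-2-methyl-8-{[2-(trimethylsilyl)ethoxy]methoxy}-2H-chromen-5-yl]propan-1-one
Product: 19 1-(2,4-dihydroxyphenyl)-3-{(2R)-8-hydroxy-2-[(2E)-4-hydroxy-4-methylpent-2-en-1-yl]-2-methyl-2H-chromen-5-yl}propan-1-one
Conditions: Bu4NF (6 equiv), THF/DMPU, 50 °C; AcOH
Reagents that add atoms: none
Why: Fluoride-induced desilylation removes both aryl silyl ethers and fragments the silylethoxymethyl ether (to fluorotrimethylsilane, ethylene and formaldehyde) under non-acidic conditions that should leave the tertiary allylic alcohol and the chromene untouched.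

Compound list
1 | 4-bromo-2-fluorophenol | Oc1ccc(Br)cc1F | starting material
2 | 4-bromo-2-fluoro-1-{[2-(trimethylsilyl)ethoxy]methoxy}benzene | C[Si](C)(C)CCOCOc1ccc(Br)cc1F | intermediate
3 | [6-bromo-2-fluoro-3-{[2-(trimethylsilyl)ethoxy]methoxy}phenyl]lithium (not isolated) | [Li]c1c(F)c(OCOCC[Si](C)(C)C)ccc1Br | intermediate
4 | 6-bromo-2-fluoro-3-{[2-(trimethylsilyl)ethoxy]methoxy}benzaldehyde | O=Cc1c(F)c(OCOCC[Si](C)(C)C)ccc1Br | intermediate
5 | (R)-(−)-linalool, (3R)-3,7-dimethylocta-1,6-dien-3-ol | C=C[C@](C)(O)CCC=C(C)C | starting material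
6 | potassium (3R)-3,7-dimethylocta-1,6-dien-3-olate (not isolated) | C=C[C@](C)([O-])CCC=C(C)C.[K+] | intermediate
7 | 6-bromo-2-{[(3R)-3,7-dimethylocta-1,6-dien-3-yl]oxy}-3-{[2-(trimethylsilyl)ethoxy]methoxy}benzaldehyde | C=C[C@](C)(Oc1c(C=O)c(Br)ccc1OCOCC[Si](C)(C)C)CCC=C(C)C | intermediate
8 | 1-bromo-3-{[(3R)-3,7-dimethylocta-1,6-dien-3-yl]oxy}-2-ethenyl-4-{[2-(trimethylsilyl)ethoxy]methoxy}benzene | C=C[C@](C)(Oc1c(C=C)c(Br)ccc1OCOCC[Si](C)(C)C)CCC=C(C)C | intermediate
9 | 1-bromo-3-{[(3R)-5-(3,3-dimethyloxiran-2-yl)-3-methylpent-1-en-3-yl]oxy}-2-ethenyl-4-{[2-(trimethylsilyl)ethoxy]methoxy}benzene (both epimers at the oxirane CH) | C=C[C@](C)(Oc1c(C=C)c(Br)ccc1OCOCC[Si](C)(C)C)CCC1OC1(C)C | intermediate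
10 | (2R)-5-bromo-2-[2-(3,3-dimethyloxiran-2-yl)ethyl]-2-methyl-8-{[2-(trimethylsilyl)ethoxy]methoxy}-2H-chromene (both epimers at the oxirane CH) | CC1(C)OC1CC[C@]1(C)C=Cc2c(Br)ccc(OCOCC[Si](C)(C)C)c2O1 | intermediate
11 | 5-[(2R)-5-bromo-2-methyl-8-{[2-(trimethylsilyl)ethoxy]methoxy}-2H-chromen-2-yl]-2-methyl-3-(phenylselanyl)pentan-2-ol (not isolated) | CC(C)(O)C([Se]c1ccccc1)CC[C@]1(C)C=Cc2c(Br)ccc(OCOCC[Si](C)(C)C)c2O1 | intermediate
12 | 3-(benzeneseleninyl)-5-[(2R)-5-bromo-2-methyl-8-{[2-(trimethylsilyl)ethoxy]methoxy}-2H-chromen-2-yl]-2-methylpentan-2-ol (not isolated) | CC(C)(O)C([Se](=O)c1ccccc1)CC[C@]1(C)C=Cc2c(Br)ccc(OCOCC[Si](C)(C)C)c2O1 | intermediate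
13 | (3E)-5-[(2R)-5-bromo-2-methyl-8-{[2-(trimethylsilyl)ethoxy]methoxy}-2H-chromen-2-yl]-2-methylpent-3-en-2-ol | CC(C)(O)/C=C/C[C@]1(C)C=Cc2c(Br)ccc(OCOCC[Si](C)(C)C)c2O1 | intermediate
14 | 2,4-dihydroxybenzaldehyde | O=Cc1ccc(O)cc1O | starting material
15 | 2,4-bis[(tert-butyldimethylsilyl)oxy]benzaldehyde | O=Cc1ccc(O[Si](C)(C)C(C)(C)C)cc1O[Si](C)(C)C(C)(C)C | intermediate
16 | 1-{2,4-bis[(tert-butyldimethylsilyl)oxy]phenyl}prop-2-en-1-ol (racemic) | C=CC(O)c1ccc(O[Si](C)(C)C(C)(C)C)cc1O[Si](C)(C)C(C)(C)C | intermediate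
17 | 1-{2,4-bis[(tert-butyldimethylsilyl)oxy]phenyl}-3-[(2R)-2-[(2E)-4-hydroxy-4-methylpent-2-en-1-yl]-2-methyl-8-{[2-(trimethylsilyl)ethoxy]methoxy}-2H-chromen-5-yl]prop-1-en-1-ol (enol, not isolated) | CC(C)(O)/C=C/C[C@]1(C)C=Cc2c(CC=C(O)c3ccc(O[Si](C)(C)C(C)(C)C)cc3O[Si](C)(C)C(C)(C)C)ccc(OCOCC[Si](C)(C)C)c2O1 | intermediate
18 | 1-{2,4-bis[(tert-butyldimethylsilyl)oxy]phenyl}-3-[(2R)-2-[(2E)-4-hydroxy-4-methylpent-2-en-1-yl]-2-methyl-8-{[2-(trimethylsilyl)ethoxy]methoxy}-2H-chromen-5-yl]propan-1-one | CC(C)(O)/C=C/C[C@]1(C)C=Cc2c(CCC(=O)c3ccc(O[Si](C)(C)C(C)(C)C)cc3O[Si](C)(C)C(C)(C)C)ccc(OCOCC[Si](C)(C)C)c2O1 | intermediate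
19 | 1-(2,4-dihydroxyphenyl)-3-{(2R)-8-hydroxy-2-[(2E)-4-hydroxy-4-methylpent-2-en-1-yl]-2-methyl-2H-chromen-5-yl}propan-1-one | CC(C)(O)/C=C/C[C@]1(C)C=Cc2c(CCC(=O)c3ccc(O)cc3O)ccc(O)c2O1 | target

Total step count: 11. Longest linear sequence: 9 (steps 1 to 7, then 10 and 11).

Steps most likely to fail

Step 3. The hindered tertiary alkoxide may add reversibly to the formyl group and start hydride transfer between aldehyde molecules, or substitution may be too slow at a carbon flanked by two ortho substituents. The fallback sets out from 4 and comes back at 7, with the ether bond made at the allyl carbon instead of the aryl carbon. Compound 4 is treated with 2-(methylsulfonyl)ethanol and NaH in DMF. Fluoride is displaced to give 6-bromo-2-[2-(methylsulfonyl)ethoxy]-3-{[2-(trimethylsilyl)ethoxy]methoxy}benzaldehyde F1, which is not isolated and loses methyl vinyl sulfone by base-induced elimination to give the phenol 6-bromo-2-hydroxy-3-{[2-(trimethylsilyl)ethoxy]methoxy}benzaldehyde F2. Commercial geraniol is converted with methyl chloroformate and pyridine into geranyl methyl carbonate F3. Palladium-catalysed asymmetric allylic O-alkylation of F2 with F3 (Pd2(dba)3·CHCl3, Trost ligand, CH2Cl2, rt) should give the branched tertiary ether 7 by attack of the phenol at the more substituted end of the π-allyl complex. The ligand enantiomer that gives the R ether would have to be established on the first run.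

Step 6. Loading of ruthenium on either hindered alkene (a 2,6-disubstituted styrene and a vinyl group on a fully substituted carbon) may be slower than catalyst decay, so that intermolecular metathesis or no reaction wins. The fallback sets out from 7 and comes back at 10 by relay ring-closing metathesis. Wittig reaction of 7 with the ylide from (hex-5-en-1-yl)triphenylphosphonium bromide and KN(SiMe3)2 (THF, −78 °C → rt) gives 1-bromo-3-{[(3R)-3,7-dimethylocta-1,6-dien-3-yl]oxy}-2-[(1Z)-hepta-1,6-dien-1-yl]-4-{[2-(trimethylsilyl)ethoxy]methoxy}benzene F4. Buffered mCPBA epoxidises its trisubstituted alkene to give 1-bromo-3-{[(3R)-5-(3,3-dimethyloxiran-2-yl)-3-methylpent-1-en-3-yl]oxy}-2-[(1Z)-hepta-1,6-dien-1-yl]-4-{[2-(trimethylsilyl)ethoxy]methoxy}benzene F5. With the same ruthenium catalyst the carbene loads on the unhindered terminal alkene of the relay arm, expels cyclopentene and is thereby delivered to the benzylic carbon. From there ring B closes onto the C2 vinyl group to give 10.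

Step 10. β-Hydride elimination may go toward the benzylic CH2 and leave an allylic alcohol instead of the ketone. Oxidative addition at the hindered, electron-rich bromide may also be slow, and the electron-rich benzylic allylic alcohol may ionise or lose a silyl group under the hot basic conditions. The fallback sets out from 13 and comes back at 19 by an aldol route.
- n-BuLi (2.2 equiv, THF, −78 °C) first deprotonates the tertiary alcohol and then exchanges bromine for lithium to give the dilithio species lithium (3E)-5-[(2R)-5-lithio-2-methyl-8-{[2-(trimethylsilyl)ethoxy]methoxy}-2H-chromen-2-yl]-2-methylpent-3-en-2-olate F6 (not isolated).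
- DMF then formylates it to (2R)-2-[(2E)-4-hydroxy-4-methylpent-2-en-1-yl]-2-methyl-8-{[2-(trimethylsilyl)ethoxy]methoxy}-2H-chromene-5-carbaldehyde F7.
- Commercial 2',4'-dihydroxyacetophenone is protected with SEMCl and NaH to give 1-(2,4-bis{[2-(trimethylsilyl)ethoxy]methoxy}phenyl)ethan-1-one F8.
- Claisen–Schmidt condensation of F7 with F8 (KOH, EtOH) gives the E chalcone (2E)-1-(2,4-bis{[2-(trimethylsilyl)ethoxy]methoxy}phenyl)-3-[(2R)-2-[(2E)-4-hydroxy-4-methylpent-2-en-1-yl]-2-methyl-8-{[2-(trimethylsilyl)ethoxy]methoxy}-2H-chromen-5-yl]prop-2-en-1-one F9.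
- Stryker's reagent [(Ph3P)CuH]6 in wet toluene reduces only the enone alkene and gives 1-(2,4-bis{[2-(trimethylsilyl)ethoxy]methoxy}phenyl)-3-[(2R)-2-[(2E)-4-hydroxy-4-methylpent-2-en-1-yl]-2-methyl-8-{[2-(trimethylsilyl)ethoxy]methoxy}-2H-chromen-5-yl]propan-1-one F10.
- Bu4NF in THF/DMPU at 60 °C, followed by AcOH, removes the three acetal ethers and gives 19.

Further compounds
F1 | step 3 | 6-bromo-2-[2-(methylsulfonyl)ethoxy]-3-{[2-(trimethylsilyl)ethoxy]methoxy}benzaldehyde (not isolated) | CS(=O)(=O)CCOc1c(C=O)c(Br)ccc1OCOCC[Si](C)(C)C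
F2 | step 3 | 6-bromo-2-hydroxy-3-{[2-(trimethylsilyl)ethoxy]methoxy}benzaldehyde | O=Cc1c(O)c(OCOCC[Si](C)(C)C)ccc1Br
F3 | step 3 | geranyl methyl carbonate, (2E)-3,7-dimethylocta-2,6-dien-1-yl methyl carbonate | COC(=O)OC/C=C(\C)CCC=C(C)C
F4 | step 6 | 1-bromo-3-{[(3R)-3,7-dimethylocta-1,6-dien-3-yl]oxy}-2-[(1Z)-hepta-1,6-dien-1-yl]-4-{[2-(trimethylsilyl)ethoxy]methoxy}benzene | C=C[C@](C)(Oc1c(/C=C\CCCC=C)c(Br)ccc1OCOCC[Si](C)(C)C)CCC=C(C)C
F5 | step 6 | 1-bromo-3-{[(3R)-5-(3,3-dimethyloxiran-2-yl)-3-methylpent-1-en-3-yl]oxy}-2-[(1Z)-hepta-1,6-dien-1-yl]-4-{[2-(trimethylsilyl)ethoxy]methoxy}benzene | C=C[C@](C)(Oc1c(/C=C\CCCC=C)c(Br)ccc1OCOCC[Si](C)(C)C)CCC1OC1(C)C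
F6 | step 10 | lithium (3E)-5-[(2R)-5-lithio-2-methyl-8-{[2-(trimethylsilyl)ethoxy]methoxy}-2H-chromen-2-yl]-2-methylpent-3-en-2-olate (not isolated) | [Li]OC(C)(C)/C=C/C[C@]1(C)C=Cc2c([Li])ccc(OCOCC[Si](C)(C)C)c2O1
F7 | step 10 | (2R)-2-[(2E)-4-hydroxy-4-methylpent-2-en-1-yl]-2-methyl-8-{[2-(trimethylsilyl)ethoxy]methoxy}-2H-chromene-5-carbaldehyde | CC(C)(O)/C=C/C[C@]1(C)C=Cc2c(C=O)ccc(OCOCC[Si](C)(C)C)c2O1
F8 | step 10 | 1-(2,4-bis{[2-(trimethylsilyl)ethoxy]methoxy}phenyl)ethan-1-one | CC(=O)c1ccc(OCOCC[Si](C)(C)C)cc1OCOCC[Si](C)(C)C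
F9 | step 10 | (2E)-1-(2,4-bis{[2-(trimethylsilyl)ethoxy]methoxy}phenyl)-3-[(2R)-2-[(2E)-4-hydroxy-4-methylpent-2-en-1-yl]-2-methyl-8-{[2-(trimethylsilyl)ethoxy]methoxy}-2H-chromen-5-yl]prop-2-en-1-one | CC(C)(O)/C=C/C[C@]1(C)C=Cc2c(/C=C/C(=O)c3ccc(OCOCC[Si](C)(C)C)cc3OCOCC[Si](C)(C)C)ccc(OCOCC[Si](C)(C)C)c2O1
F10 | step 10 | 1-(2,4-bis{[2-(trimethylsilyl)ethoxy]methoxy}phenyl)-3-[(2R)-2-[(2E)-4-hydroxy-4-methylpent-2-en-1-yl]-2-methyl-8-{[2-(trimethylsilyl)ethoxy]methoxy}-2H-chromen-5-yl]propan-1-one | CC(C)(O)/C=C/C[C@]1(C)C=Cc2c(CCC(=O)c3ccc(OCOCC[Si](C)(C)C)cc3OCOCC[Si](C)(C)C)ccc(OCOCC[Si](C)(C)C)c2O1
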